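**Strategy.** Ring B of the target (C1–C2–C3–C4–C4a–C8a) is treated as the one-carbon homologue of the five-membered ring of a 3-aryl-1-indanone. C4, the =CH on ring A, is the former indanone carbonyl carbon, C2 (bearing C9) is the ester-bearing carbon, and C3 is the inserted atom. A Dowd–Beckwith radical rearrangement of an enantioenriched, benzyl-protected methyl 3-aryl-2-(bromomethyl)-1-oxoindane-2-carboxylate forms C3–C4, cuts C2–C4 and gives the 4-oxotetralin-2-carboxylate in one operation. C1 comes from an asymmetric reductive Heck cyclisation, and C2 is settled by equilibration. The surviving C4 ketone then directs formylation to C3 and, after reduction and acid, becomes the C3=C4 enal.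

Key step: step 7

Assumptions: ring-B compounds carry the target's 1,2-dihydronaphthalene numbering (C1 = ArCH, C2 = CH bearing C9, C3, C4 next to ring A); the bisphosphine antipode in step 4 is taken to be the one that gives the 3S indanone; O-benzylvanillin is purchased.

Step 1
Reactants: 1 acetosyringone; 2 benzyl bromide
Product: 3 1-[4-(benzyloxy)-3,5-dimethoxyphenyl]ethan-1-one
Conditions: BnBr, K2CO3, DMF, 60 °C
Reagents that add atoms: benzyl bromide (2), BrCc1ccccc1
Why: Williamson ether synthesis, in which the phenoxide of 1 is alkylated by the benzylic bromide while the methyl ketone is inert to carbonate.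

Step 2
Reactants: 3 1-[4-(benzyloxy)-3,5-dimethoxyphenyl]ethan-1-one; 4 N-bromosuccinimide
Product: 5 1-[4-(benzyloxy)-2-bromo-3,5-dimethoxyphenyl]ethan-1-one
Conditions: NBS (1.05 equiv), MeCN, 0 °C to rt, dark
Reagents that add atoms: N-bromosuccinimide (4), O=C1CCC(=O)N1Br
Why: Electrophilic aromatic bromination at one of the two equivalent free ring positions (each ortho to one methoxy and para to the other), where the non-acidic polar medium should favour nuclear over α-keto bromination.

Step 3
Reactants: 5 1-[4-(benzyloxy)-2-bromo-3,5-dimethoxyphenyl]ethan-1-one; 6 4-(benzyloxy)-3-methoxybenzaldehyde (O-benzylvanillin)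
Product: 7 (2E)-1-[4-(benzyloxy)-2-bromo-3,5-dimethoxyphenyl]-3-[4-(benzyloxy)-3-methoxyphenyl]prop-2-en-1-one
Conditions: KOH, EtOH–THF, rt
Reagents that add atoms: 4-(benzyloxy)-3-methoxybenzaldehyde (6), COc1cc(C=O)ccc1OCc1ccccc1
Why: Claisen–Schmidt condensation of the methyl ketone enolate with a non-enolisable aldehyde, dehydration giving the E-enone while the aryl bromide and benzyl ethers are untouched.

Step 4
Reactants: 7 (2E)-1-[4-(benzyloxy)-2-bromo-3,5-dimethoxyphenyl]-3-[4-(benzyloxy)-3-methoxyphenyl]prop-2-en-1-one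
Product: 8 (3S)-5-(benzyloxy)-3-[4-(benzyloxy)-3-methoxyphenyl]-4,6-dimethoxy-2,3-dihydro-1H-inden-1-one
Conditions: Pd(OAc)2 (5 mol %), (R)-3,5-Xyl-MeO-BIPHEP (7 mol %), HCO2Na, ethylene glycol–DMF, 90 °C
Reagents that add atoms: none
Why: Asymmetric intramolecular reductive Heck reaction, in which oxidative addition at C–Br, enantio-determining insertion of the enone into the aryl–Pd bond under the chiral bisphosphine (glycol aiding bromide dissociation) and formate-derived hydride reduction of the Pd enolate set the 3S centre that becomes C1 of the target.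

Step 5
Reactants: 8 (3S)-5-(benzyloxy)-3-[4-(benzyloxy)-3-methoxyphenyl]-4,6-dimethoxy-2,3-dihydro-1H-inden-1-one; 9 dimethyl carbonate
Product: 10 methyl (2R,3S)-5-(benzyloxy)-3-[4-(benzyloxy)-3-methoxyphenyl]-4,6-dimethoxy-1-oxo-2,3-dihydro-1H-indene-2-carboxylate (trans keto form, C2 labile)
Conditions: NaH, (MeO)2CO, THF, 60 °C; then 1 M HCl
Reagents that add atoms: dimethyl carbonate (9), COC(=O)OC
Why: Claisen-type C-acylation of the ketone enolate, driven by formation of the stabilised β-keto ester enolate, with C3–H not α to a carbonyl and therefore expected to keep its configuration.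

Step 6
Reactants: 10 methyl (2R,3S)-5-(benzyloxy)-3-[4-(benzyloxy)-3-methoxyphenyl]-4,6-dimethoxy-1-oxo-2,3-dihydro-1H-indene-2-carboxylate; 11 dibromomethane
Product: 12 methyl (2R,3S)-5-(benzyloxy)-3-[4-(benzyloxy)-3-methoxyphenyl]-2-(bromomethyl)-4,6-dimethoxy-1-oxo-2,3-dihydro-1H-indene-2-carboxylate (CH2Br trans to the C3 aryl group)
Conditions: NaH, THF–DMPU, 0 °C; CH2Br2 (10 equiv), 60 °C
Reagents that add atoms: dibromomethane (11), BrCBr
Why: SN2 C-alkylation of the β-keto ester enolate with excess dihalide, expected anti to the C3 aryl group, where the configuration of the quaternary C2 is immaterial because that carbon becomes a radical in step 7.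

Step 7
Reactants: 12 methyl (2R,3S)-5-(benzyloxy)-3-[4-(benzyloxy)-3-methoxyphenyl]-2-(bromomethyl)-4,6-dimethoxy-1-oxo-2,3-dihydro-1H-indene-2-carboxylate
Product: 14 methyl (1S,2S)-7-(benzyloxy)-1-[4-(benzyloxy)-3-methoxyphenyl]-6,8-dimethoxy-4-oxo-1,2,3,4-tetrahydronaphthalene-2-carboxylate (trans), via cis keto ester 13 (not isolated)
Conditions: Bu3SnH (1.3 equiv) and AIBN (0.2 equiv) added over 6 h, PhH (0.01 M), 80 °C; hexane/MeCN partition; then NaOMe (0.3 equiv), MeOH–THF, rt
Reagents that add atoms: none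
Why: Dowd–Beckwith ring expansion, known for 2-(halomethyl)-1-indanone-2-carboxylates: the tin radical abstracts bromine, the primary radical adds to the indanone carbonyl in a 3-exo-trig closure, and the cyclopropyloxy radical undergoes β-scission of the old carbonyl–C2 bond, so the CH2 carbon becomes C3, C3–C4 forms, C2–C4 breaks and ring B arises by one-carbon enlargement. Fragmentation towards the tertiary, ester-stabilised C2 radical is favoured over reversion or aryl radical formation, and slow stannane addition at high dilution should hold back premature reduction of the primary radical. The C2 centre is created when the stannane transfers hydrogen to that radical, presumably anti to the pseudo-axial C1 aryl group, which should give the cis ester 13 first. Because C2–H is α to the ester, catalytic methoxide should then equilibrate it to the trans isomer 14, in which the aryl group (pseudo-axial to avoid the peri C8 methoxy) and the ester are anti. C1 is not touched by the radical chain and should survive the methoxide stage, since peri strain holds C1–H near the plane of ring A where it is poorly aligned for deprotonation.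

Step 8
Reactants: 14 methyl (1S,2S)-7-(benzyloxy)-1-[4-(benzyloxy)-3-methoxyphenyl]-6,8-dimethoxy-4-oxo-1,2,3,4-tetrahydronaphthalene-2-carboxylate; 15 methyl formate
Product: 16 methyl (1S,2R,3Z)-7-(benzyloxy)-1-[4-(benzyloxy)-3-methoxyphenyl]-3-(hydroxymethylidene)-6,8-dimethoxy-4-oxo-1,2,3,4-tetrahydronaphthalene-2-carboxylate
Conditions: NaOMe (3 equiv), HCO2Me, THF, 0 °C to rt; then cold 1 M HCl
Reagents that add atoms: methyl formate (15), COC=O
Why: Crossed Claisen formylation at C3, the only enolisable position α to the ketone, driven by the stabilised β-keto aldehyde enolate and leaving C1 and C2 unchanged (the C2 descriptor changes only through CIP priorities).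

Step 9
Reactants: 16 methyl (1S,2R,3Z)-7-(benzyloxy)-1-[4-(benzyloxy)-3-methoxyphenyl]-3-(hydroxymethylidene)-6,8-dimethoxy-4-oxo-1,2,3,4-tetrahydronaphthalene-2-carboxylate; 17 2-iodopropane
Product: 18 methyl (1S,2R,3E)-7-(benzyloxy)-1-[4-(benzyloxy)-3-methoxyphenyl]-6,8-dimethoxy-4-oxo-3-[(propan-2-yloxy)methylidene]-1,2,3,4-tetrahydronaphthalene-2-carboxylate
Conditions: iPrI, K2CO3, acetone, reflux
Reagents that add atoms: 2-iodopropane (17), CC(C)I
Why: O-alkylation of the β-keto aldehyde enolate with a secondary iodide (classical isopropoxymethylene ketone formation), which for steric reasons goes to oxygen and not to C3, with a weak heterogeneous base that should leave C2–H alone; either enol ether geometry serves.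

Step 10
Reactants: 18 methyl (1S,2R,3E)-7-(benzyloxy)-1-[4-(benzyloxy)-3-methoxyphenyl]-6,8-dimethoxy-4-oxo-3-[(propan-2-yloxy)methylidene]-1,2,3,4-tetrahydronaphthalene-2-carboxylate
Product: 20 (1S,2R)-7-(benzyloxy)-1-[4-(benzyloxy)-3-methoxyphenyl]-2-(hydroxymethyl)-6,8-dimethoxy-1,2-dihydronaphthalene-3-carbaldehyde, via diol enol ether 19 (not isolated)
Conditions: LiAlH4, THF, −10 to 0 °C; then 1 M HCl, THF, 0 °C to rt
Reagents that add atoms: water, O
Why: Hydride reduces the ester to the C9 alcohol and the vinylogous ester carbonyl in the 1,2 sense, after which dilute acid ionises the benzylic, allylic C4 alcohol and hydrolyses the enol ether with allylic transposition (the classical alkoxymethylene ketone to enal sequence), giving the C3=C4 enal without involving C1 or C2.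

Step 11
Reactants: 20 (1S,2R)-7-(benzyloxy)-1-[4-(benzyloxy)-3-methoxyphenyl]-2-(hydroxymethyl)-6,8-dimethoxy-1,2-dihydronaphthalene-3-carbaldehyde
Product: 21 (1S,2R)-7-hydroxy-1-(4-hydroxy-3-methoxyphenyl)-2-(hydroxymethyl)-6,8-dimethoxy-1,2-dihydronaphthalene-3-carbaldehyde
Conditions: BCl3, pentamethylbenzene, CH2Cl2, −78 °C; then MeOH, aq NaHCO3
Reagents that add atoms: none
Why: Lewis-acid debenzylation of aryl benzyl ethers with a non-basic benzyl cation scavenger at low temperature, chosen because it should spare the enal, the C3=C4 bond and the aryl methyl ethers, which hydrogenolysis would not.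

**Compound list**

1 | acetosyringone, 1-(4-hydroxy-3,5-dimethoxyphenyl)ethan-1-one | CC(=O)c1cc(OC)c(O)c(OC)c1 | starting material
2 | benzyl bromide | BrCc1ccccc1 | starting material
3 | 1-[4-(benzyloxy)-3,5-dimethoxyphenyl]ethan-1-one | CC(=O)c1cc(OC)c(OCc2ccccc2)c(OC)c1 | intermediate
4 | N-bromosuccinimide | O=C1CCC(=O)N1Br | starting material
5 | 1-[4-(benzyloxy)-2-bromo-3,5-dimethoxyphenyl]ethan-1-one | CC(=O)c1cc(OC)c(OCc2ccccc2)c(OC)c1Br | intermediate
6 | 4-(benzyloxy)-3-methoxybenzaldehyde (O-benzylvanillin) | COc1cc(C=O)ccc1OCc1ccccc1 | starting material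
7 | (2E)-1-[4-(benzyloxy)-2-bromo-3,5-dimethoxyphenyl]-3-[4-(benzyloxy)-3-methoxyphenyl]prop-2-en-1-one | COc1cc(/C=C/C(=O)c2cc(OC)c(OCc3ccccc3)c(OC)c2Br)ccc1OCc1ccccc1 | intermediate
8 | (3S)-5-(benzyloxy)-3-[4-(benzyloxy)-3-methoxyphenyl]-4,6-dimethoxy-2,3-dihydro-1H-inden-1-one | COc1cc([C@H]2c3c(cc(OC)c(OCc4ccccc4)c3OC)C(=O)C2)ccc1OCc1ccccc1 | intermediate
9 | dimethyl carbonate | COC(=O)OC | starting material
10 | methyl (2R,3S)-5-(benzyloxy)-3-[4-(benzyloxy)-3-methoxyphenyl]-4,6-dimethoxy-1-oxo-2,3-dihydro-1H-indene-2-carboxylate (trans keto form) | COc1cc([C@H]2c3c(cc(OC)c(OCc4ccccc4)c3OC)C(=O)[C@@H]2C(=O)OC)ccc1OCc1ccccc1 | intermediate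
11 | dibromomethane | BrCBr | starting material
12 | methyl (2R,3S)-5-(benzyloxy)-3-[4-(benzyloxy)-3-methoxyphenyl]-2-(bromomethyl)-4,6-dimethoxy-1-oxo-2,3-dihydro-1H-indene-2-carboxylate | COc1cc([C@H]2c3c(cc(OC)c(OCc4ccccc4)c3OC)C(=O)[C@@]2(CBr)C(=O)OC)ccc1OCc1ccccc1 | intermediate
13 | methyl (1S,2R)-7-(benzyloxy)-1-[4-(benzyloxy)-3-methoxyphenyl]-6,8-dimethoxy-4-oxo-1,2,3,4-tetrahydronaphthalene-2-carboxylate (1,2-cis) | COc1cc([C@H]2c3c(cc(OC)c(OCc4ccccc4)c3OC)C(=O)C[C@H]2C(=O)OC)ccc1OCc1ccccc1 | intermediate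
14 | methyl (1S,2S)-7-(benzyloxy)-1-[4-(benzyloxy)-3-methoxyphenyl]-6,8-dimethoxy-4-oxo-1,2,3,4-tetrahydronaphthalene-2-carboxylate (1,2-trans) | COc1cc([C@H]2c3c(cc(OC)c(OCc4ccccc4)c3OC)C(=O)C[C@@H]2C(=O)OC)ccc1OCc1ccccc1 | intermediate
15 | methyl formate | COC=O | starting material
16 | methyl (1S,2R,3Z)-7-(benzyloxy)-1-[4-(benzyloxy)-3-methoxyphenyl]-3-(hydroxymethylidene)-6,8-dimethoxy-4-oxo-1,2,3,4-tetrahydronaphthalene-2-carboxylate | COc1cc([C@H]2c3c(cc(OC)c(OCc4ccccc4)c3OC)C(=O)/C(=C\O)[C@@H]2C(=O)OC)ccc1OCc1ccccc1 | intermediate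
17 | 2-iodopropane | CC(C)I | starting material
18 | methyl (1S,2R,3E)-7-(benzyloxy)-1-[4-(benzyloxy)-3-methoxyphenyl]-6,8-dimethoxy-4-oxo-3-[(propan-2-yloxy)methylidene]-1,2,3,4-tetrahydronaphthalene-2-carboxylate | COc1cc([C@H]2c3c(cc(OC)c(OCc4ccccc4)c3OC)C(=O)/C(=C/OC(C)C)[C@@H]2C(=O)OC)ccc1OCc1ccccc1 | intermediate
19 | (1S,2R,3E)-7-(benzyloxy)-1-[4-(benzyloxy)-3-methoxyphenyl]-2-(hydroxymethyl)-6,8-dimethoxy-3-[(propan-2-yloxy)methylidene]-1,2,3,4-tetrahydronaphthalen-4-ol (both C4 epimers) | COc1cc([C@H]2c3c(cc(OC)c(OCc4ccccc4)c3OC)C(O)/C(=C/OC(C)C)[C@@H]2CO)ccc1OCc1ccccc1 | intermediate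
20 | (1S,2R)-7-(benzyloxy)-1-[4-(benzyloxy)-3-methoxyphenyl]-2-(hydroxymethyl)-6,8-dimethoxy-1,2-dihydronaphthalene-3-carbaldehyde | COc1cc([C@H]2c3c(cc(OC)c(OCc4ccccc4)c3OC)C=C(C=O)[C@@H]2CO)ccc1OCc1ccccc1 | intermediate
21 | (1S,2R)-7-hydroxy-1-(4-hydroxy-3-methoxyphenyl)-2-(hydroxymethyl)-6,8-dimethoxy-1,2-dihydronaphthalene-3-carbaldehyde [(3R,4S) in 3,4-dihydronaphthalene-2-carbaldehyde numbering] | COc1cc([C@H]2c3c(cc(OC)c(O)c3OC)C=C(C=O)[C@@H]2CO)ccc1O | target

**Step count.** Total: 11 steps. Longest linear sequence: 11 steps (1 to 21).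

**Steps most likely to fail**

Step 7. Hydrogen transfer to the primary radical may outrun its addition to the electron-rich aryl ketone carbonyl, giving simple reduction instead of ring enlargement. The methoxide stage may also stop short of complete conversion to the trans ester. The fallback sets out from 10 and replaces the radical chain by the zinc-carbenoid chain extension of β-keto esters. With Et2Zn and CH2I2 in CH2Cl2 at 0 °C to rt, the zinc enolate of 10 should be cyclopropanated, and the resulting donor–acceptor cyclopropoxide should fragment to the ring-enlarged C2 zinc ester enolate. Protonation with aqueous NH4Cl should give the 13/14 mixture, and the methoxide equilibration of step 7 brings the sequence back to 14. No compound outside the list is formed (F0).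

Step 4. Enantioface discrimination may be weak if bromide stays on palladium, and hydride reduction of the aryl–palladium species or of the enone may compete with cyclisation at the doubly ortho-substituted carbon. The fallback sets out from 7. Miyaura borylation (B2pin2, PdCl2(dppf), KOAc, dioxane, 85 °C) should give (2E)-1-[4-(benzyloxy)-3,5-dimethoxy-2-(4,4,5,5-tetramethyl-1,3,2-dioxaborolan-2-yl)phenyl]-3-[4-(benzyloxy)-3-methoxyphenyl]prop-2-en-1-one F1. A rhodium-catalysed asymmetric intramolecular 1,4-addition of the arylboronate to the enone ([Rh(C2H4)2Cl]2, MonoPhos of the appropriate antipode, aqueous K3PO4, toluene) should then close the five-membered ring and return to the route at 8.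

Step 11. The Lewis acid may degrade the electron-rich hydroxy enal (ionisation, aromatisation) or cleave the benzyl ethers incompletely. The fallback changes the protecting-group plan, sets out from 14 and comes back at 21.
- Hydrogenolysis (H2, Pd/C, EtOAc), done before any C=C bond exists, should give methyl (1S,2S)-7-hydroxy-1-(4-hydroxy-3-methoxyphenyl)-6,8-dimethoxy-4-oxo-1,2,3,4-tetrahydronaphthalene-2-carboxylate F2.
- MOMCl and iPr2NEt should convert it into methyl (1S,2S)-1-[3-methoxy-4-(methoxymethoxy)phenyl]-6,8-dimethoxy-7-(methoxymethoxy)-4-oxo-1,2,3,4-tetrahydronaphthalene-2-carboxylate F3.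
- Formylation as in step 8 should give the hydroxymethylidene ketone, methyl (1S,2R,3Z)-3-(hydroxymethylidene)-1-[3-methoxy-4-(methoxymethoxy)phenyl]-6,8-dimethoxy-7-(methoxymethoxy)-4-oxo-1,2,3,4-tetrahydronaphthalene-2-carboxylate F4.
- O-Alkylation as in step 9 should give the isopropoxymethylidene ketone, methyl (1S,2R,3E)-1-[3-methoxy-4-(methoxymethoxy)phenyl]-6,8-dimethoxy-7-(methoxymethoxy)-4-oxo-3-[(propan-2-yloxy)methylidene]-1,2,3,4-tetrahydronaphthalene-2-carboxylate F5.
- LiAlH4 reduction should give the diol, (1S,2R,3E)-2-(hydroxymethyl)-1-[3-methoxy-4-(methoxymethoxy)phenyl]-6,8-dimethoxy-7-(methoxymethoxy)-3-[(propan-2-yloxy)methylidene]-1,2,3,4-tetrahydronaphthalen-4-ol F6.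
- Aqueous HCl in THF at 40 °C should then unmask the enal and remove both methoxymethyl groups in the same operation, giving 21.

**Further compounds**

F0 | step 7 | none | none
F1 | step 4 | (2E)-1-[4-(benzyloxy)-3,5-dimethoxy-2-(4,4,5,5-tetramethyl-1,3,2-dioxaborolan-2-yl)phenyl]-3-[4-(benzyloxy)-3-methoxyphenyl]prop-2-en-1-one | COc1cc(/C=C/C(=O)c2cc(OC)c(OCc3ccccc3)c(OC)c2B4OC(C)(C)C(C)(C)O4)ccc1OCc1ccccc1
F2 | step 11 | methyl (1S,2S)-7-hydroxy-1-(4-hydroxy-3-methoxyphenyl)-6,8-dimethoxy-4-oxo-1,2,3,4-tetrahydronaphthalene-2-carboxylate | COc1cc([C@H]2c3c(cc(OC)c(O)c3OC)C(=O)C[C@@H]2C(=O)OC)ccc1O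
F3 | step 11 | methyl (1S,2S)-1-[3-methoxy-4-(methoxymethoxy)phenyl]-6,8-dimethoxy-7-(methoxymethoxy)-4-oxo-1,2,3,4-tetrahydronaphthalene-2-carboxylate | COc1cc([C@H]2c3c(cc(OC)c(OCOC)c3OC)C(=O)C[C@@H]2C(=O)OC)ccc1OCOC
F4 | step 11 | methyl (1S,2R,3Z)-3-(hydroxymethylidene)-1-[3-methoxy-4-(methoxymethoxy)phenyl]-6,8-dimethoxy-7-(methoxymethoxy)-4-oxo-1,2,3,4-tetrahydronaphthalene-2-carboxylate | COc1cc([C@H]2c3c(cc(OC)c(OCOC)c3OC)C(=O)/C(=C\O)[C@@H]2C(=O)OC)ccc1OCOC
F5 | step 11 | methyl (1S,2R,3E)-1-[3-methoxy-4-(methoxymethoxy)phenyl]-6,8-dimethoxy-7-(methoxymethoxy)-4-oxo-3-[(propan-2-yloxy)methylidene]-1,2,3,4-tetrahydronaphthalene-2-carboxylate | COc1cc([C@H]2c3c(cc(OC)c(OCOC)c3OC)C(=O)/C(=C/OC(C)C)[C@@H]2C(=O)OC)ccc1OCOC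
F6 | step 11 | (1S,2R,3E)-2-(hydroxymethyl)-1-[3-methoxy-4-(methoxymethoxy)phenyl]-6,8-dimethoxy-7-(methoxymethoxy)-3-[(propan-2-yloxy)methylidene]-1,2,3,4-tetrahydronaphthalen-4-ol (both C4 epimers) | COc1cc([C@H]2c3c(cc(OC)c(OCOC)c3OC)C(O)/C(=C/OC(C)C)[C@@H]2CO)ccc1OCOC
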